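(The runs stem from a simulated flask for substances that don't exist; noise was put on by code.)

Place the readings of the flask early, and choose their times by how fast target is lost.

all flasks: gas 0.074 mM (held)

| flask | starting material | remark | time |
|---|---|---|---|
| winter | 0.50 mM | run made earlier |  |
| dusk | 0.75 mM | run made earlier |  |
| flask | 1.0 mM |  | 20 min |

| winter: time / min | winter: target / % | dusk: time / min | dusk: target / % |
|---|---|---|---|
| 0.167 | 54.9 | 0.167 | 43.2 |
| 0.417 | 54.9 | 0.417 | 59.6 |
| 1.00 | 20.2 | 1.00 | 22.9 |
| 2.50 | 2.1 | 2.50 | 1.1 |
| 6.00 | 0 | 6.00 | 0 |
| 15.0 | 0.1 | 15.0 | 0 |

(each reading ± 0.3 percentage points)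

* time up to 20 min at which target stands highest
* the amount of target, in percent of the starting material charged, at that time
* earliest time at which at least nineteen twentieths of that best amount are there, in min
* latest time at which they still are, in min

- at the start none of reagent is dissolved
- the numbers in the tables scatter by 0.3 percentage points (one standard deviation)
- candidate steps: gas <-> reagent; starting material + reagent -> target; target -> over-reaction product; starting material + 2 reagent -> side product

Take making as finished by 1.00 min in the winter and dusk runs. Their summed target falls by 1.73 min⁻¹ as a first-order rate, so target halves in 0.400 min once making has stopped. Call this the tail half-life; it is far shorter than the longest time allowed.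

Next take making as constant. The first dusk reading, put on the flask's charge with its loss added back, gives 2.22 min⁻¹ as a fraction of that charge. Counting the whole charge as target puts the flask's peak at 0.450 min and 69.5 %.

That whole charge is the weak link. Carrying the winter reading at 1.00 min back along the tail, over a making time of 0.225 min, gives a target share of 93.5 %. My reckoning for the flask therefore stands at 0.421 min and 66.4 %.

The forecast differs: 55.5 % at 0.5 min, later and lower than mine, with a window from 0.45 min to 0.56 min, on the ground that “starting material should run out at about 0.5 min”.

The flask gives 59.6 % at 0.421 min, with the window from 0.340 min to 0.503 min.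

    gas ⇌ reagent, rate k1*(csat - [reagent]) (kL = 0.680 s⁻¹)
    starting material + reagent → target (k = 6400 M⁻¹ s⁻¹)
    target → over-reaction product (k = 0.0280 s⁻¹)
    starting material + 2 reagent → side product (k = 3.40 × 10⁷ M⁻² s⁻¹)

At 0.216 min the flask makes target 3.03 times faster than it uses it. Yet the half-life of target on its path to over-reaction product, 0.41 min, is short against 20 min, and the flask holds 0 % target at 20.0 min. In the flask, the tail half-life carries 7.91 % at 1.69 min on to 4.62 % at 2.00 min, where 4.66 % stands. For the neighbour flask left until 5.0 min, it carries that amount on to 0.0257 %; the computed amount is 0.0301 %.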